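The isoflavone is cut through ring A at the C8–C8a and C4a–C5 bonds, leaving ring C as a 4-pyranone that already carries the chroman (ring B) on C3. The key step exploits the 1,3-related oxygens on C5 and C7 of ring A and its fusion to ring C through C4a–C8a: a 1-methoxy-1,3-bis(silyloxy)butadiene supplies C5–C8 with both oxygens in place, and a bromine on the pyranone carbon that becomes C4a leaves as HBr, so the new ring aromatises without an oxidant. The precursor is 3-[8-(benzyloxy)-2,2-dimethylchroman-5-yl]-5-bromo-4H-pyran-4-one, made by Suzuki coupling; hydrogenolysis of the benzyl ether then gives the target.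

Key step: step 11

Remark on the chemistry: the target has no stereocentre. Bromine is put on the chroman only after the 8-hydroxyl has been freed, because a free phenol directs bromination to its para position (chroman C5). Bromination of 2-(benzyloxy)phenol itself would go para to the hydroxyl and end up at chroman C6. Compounds 1, 2, 9 and 12 are taken as commercial.

Step 1
Reactants: 1 2-(benzyloxy)phenol; 2 3-chloro-3-methylbut-1-yne
Product: 3 1-(benzyloxy)-2-[(2-methylbut-3-yn-2-yl)oxy]benzene
Conditions: DBU (1.3 equiv), CuCl2·2H2O (cat.), MeCN, 0 °C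
Reagents that add atoms: none
Why: Copper-catalysed propargylic O-alkylation of the phenol by the tertiary propargylic chloride gives the aryl 1,1-dimethylpropargyl ether, and the benzyl ether is inert.

Step 2
Reactants: 3 1-(benzyloxy)-2-[(2-methylbut-3-yn-2-yl)oxy]benzene
Product: 4 8-(benzyloxy)-2,2-dimethyl-2H-chromene
Conditions: PhNEt2, 190 °C
Reagents that add atoms: none
Why: Aromatic propargyl Claisen rearrangement to the only free ortho position, followed by 1,5-hydrogen shift and 6π oxa-electrocyclisation, closes the 2,2-dimethyl-2H-chromene; the other ortho position is blocked by the benzyloxy group.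

Step 3
Reactants: 4 8-(benzyloxy)-2,2-dimethyl-2H-chromene
Product: 5 2,2-dimethylchroman-8-ol
Conditions: H2 (1 atm), 10% Pd/C, EtOAc/EtOH, 20 °C
Reagents that add atoms: none
Why: Heterogeneous catalytic hydrogenation saturates the styrenic C3=C4 bond and hydrogenolyses the benzyl ether in one operation, freeing the 8-hydroxyl that directs the next step; the non-benzylic aryl–O–C(CH3)2 bond of the chroman survives.

Step 4
Reactants: 5 2,2-dimethylchroman-8-ol
Product: 6 5-bromo-2,2-dimethylchroman-8-ol
Conditions: NBS (1.0 equiv), MeCN, −10 → 0 °C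
Reagents that add atoms: N-bromosuccinimide, O=C1CCC(=O)N1Br
Why: Electrophilic aromatic bromination should go para to the free hydroxyl (C5), the strongest activator on the ring, as in the para-bromination of 2-alkoxyphenols; one equivalent at low temperature limits attack at C7 and dibromination.

Step 5
Reactants: 6 5-bromo-2,2-dimethylchroman-8-ol
Product: 7 8-(benzyloxy)-5-bromo-2,2-dimethylchroman
Conditions: BnBr, K2CO3, DMF, 20 °C
Reagents that add atoms: benzyl bromide, BrCc1ccccc1
Why: Williamson etherification of the phenoxide puts back a benzyl ether that is stable to the palladium couplings and to the silyl triflate of the key step.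

Step 6
Reactants: 7 8-(benzyloxy)-5-bromo-2,2-dimethylchroman
Product: 8 2-[8-(benzyloxy)-2,2-dimethylchroman-5-yl]-4,4,5,5-tetramethyl-1,3,2-dioxaborolane
Conditions: B2pin2, PdCl2(dppf) (3 mol %), KOAc, 1,4-dioxane, 90 °C
Reagents that add atoms: bis(pinacolato)diboron, CC1(C)OB(OC1(C)C)B1OC(C)(C)C(C)(C)O1
Why: Miyaura borylation of the electron-rich aryl bromide with the weak acetate base gives the pinacol boronate without homocoupling.

Step 7
Reactants: 9 4H-pyran-4-one
Product: 10 3,5-dibromo-4H-pyran-4-one
Conditions: Br2 (2.2 equiv), pyridine, CH2Cl2, 0 → 20 °C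
Reagents that add atoms: bromine, BrBr
Why: Electrophilic α-halogenation of the vinylogous ester on both enone arms (bromine addition, then pyridine-mediated loss of HBr) is the reaction type that turns chromones into 3-bromochromones.

Step 8
Reactants: 8 2-[8-(benzyloxy)-2,2-dimethylchroman-5-yl]-4,4,5,5-tetramethyl-1,3,2-dioxaborolane; 10 3,5-dibromo-4H-pyran-4-one (3 equiv)
Product: 11 3-[8-(benzyloxy)-2,2-dimethylchroman-5-yl]-5-bromo-4H-pyran-4-one
Conditions: PdCl2(dppf) (5 mol %), K3PO4, 1,4-dioxane/H2O, 70 °C
Reagents that add atoms: none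
Why: Suzuki–Miyaura cross-coupling on the symmetrical dibromide should stop at mono-arylation because the dibromide is in excess and can be recovered, and the mild phosphate base spares the pyranone ring.

Step 9
Reactants: 12 methyl acetoacetate
Product: 13 methyl 3-(trimethylsilyloxy)but-2-enoate
Conditions: Me3SiCl, Et3N, hexane, 20 °C
Reagents that add atoms: chlorotrimethylsilane, C[Si](C)(C)Cl
Why: Soft enolisation of the β-keto ester and O-silylation give the silyl enol ether; its alkene geometry is of no consequence.

Step 10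
Reactants: 13 methyl 3-(trimethylsilyloxy)but-2-enoate
Product: 15 1-methoxy-1,3-bis(trimethylsilyloxy)buta-1,3-diene, via lithium dienolate 14 (not isolated)
Conditions: LDA, THF, −78 °C; Me3SiCl, −78 → 20 °C
Reagents that add atoms: chlorotrimethylsilane, C[Si](C)(C)Cl
Why: Kinetic γ-deprotonation at the methyl group and O-silylation of the resulting ester dienolate give the 1,3-bis(silyloxy)diene, which is used freshly distilled.

Step 11
Reactants: 11 3-[8-(benzyloxy)-2,2-dimethylchroman-5-yl]-5-bromo-4H-pyran-4-one; 15 1-methoxy-1,3-bis(trimethylsilyloxy)buta-1,3-diene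
Product: 19 3-[8-(benzyloxy)-2,2-dimethylchroman-5-yl]-5,7-dihydroxy-4H-chromen-4-one, via silyloxypyrylium triflate 16 (not isolated), via cis-fused bromo cycloadduct 17 (not isolated), via dihydrochromenone silyl ketal 18 (not isolated)
Conditions: Me3SiOSO2CF3 (1.3 equiv), CH2Cl2, 20 °C, 1 h; 15 (2 equiv), −78 → 20 °C; DBU (4 equiv), 0 → 40 °C; 1 M HCl, THF, 20 °C
Reagents that add atoms: none
Why: Proposed new method: Me3SiOSO2CF3 silylates the pyranone carbonyl to the 4-silyloxypyrylium salt 16, the CH2 terminus of diene 15 adds to its free α-carbon next to C–Br (pyranone C6, future C8a) in a vinylogous Mukaiyama–Michael step, and the resulting 5-bromo-4-silyloxy-2H-pyran enol ether attacks the silylated ester carbon of the same chain through pyranone C5 (future C4a), so that C8–C8a and C4a–C5 arise in a stepwise polar [4+2] addition across the bromo-bearing alkene to give adduct 17. The closest known reaction types are the Diels–Alder/aromatisation of 1,3-dioxygenated silyloxydienes with halo-quinones and the silyl-triflate-promoted additions and tandem annulations of silyloxydienes on 4-silyloxybenzopyrylium salts; a 3-bromo-4-pyranone has not been used in this way. Ring A closes as a six-membered carbocycle by 6-(enolexo)-exo-trig attack of the enol ether carbon on the activated ester carbonyl, and no stereocentre has to be controlled because the cis ring-fusion centres and the ketal carbon of 17 are erased on aromatisation. Since H-8a and Br are cis in 17, DBU has to remove HBr by a syn elimination (or by an anti elimination after reversible opening of the O1–C8a bond) to give the vinylogous ester 18 while C7 is still a silyl enol ether and cannot trigger a retro-oxa-Michael opening of ring C; 18 then loses methanol and, on acidic work-up, its silyl groups, and tautomerises to the 5,7-diol. The step needs site selectivity between the two enone arms and one orientation of the diene: the twisted ortho-substituted chromanyl group shields C2 while bromine leaves C6 open and inductively activated, only the bromo-bearing arm can aromatise, and the polarity match of the nucleophilic CH2 terminus with the pyrylium α-carbon fixes the orientation that places the oxygens on C5 and C7.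

Step 12
Reactants: 19 3-[8-(benzyloxy)-2,2-dimethylchroman-5-yl]-5,7-dihydroxy-4H-chromen-4-one
Product: 20 3-(8-hydroxy-2,2-dimethylchroman-5-yl)-5,7-dihydroxy-4H-chromen-4-one (target)
Conditions: H2 (1 atm), 10% Pd/C, EtOAc/MeOH, 20 °C
Reagents that add atoms: none
Why: Catalytic hydrogenolysis of the benzyl aryl ether frees the last phenol; the reaction is stopped once 19 is consumed so that the chromone C2=C3 bond and the chroman ether are left untouched.

Compound list
1 | 2-(benzyloxy)phenol | Oc1ccccc1OCc1ccccc1 | starting material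
2 | 3-chloro-3-methylbut-1-yne | CC(C)(Cl)C#C | starting material
3 | 1-(benzyloxy)-2-[(2-methylbut-3-yn-2-yl)oxy]benzene | C#CC(C)(C)Oc1ccccc1OCc1ccccc1 | intermediate
4 | 8-(benzyloxy)-2,2-dimethyl-2H-chromene | CC1(C)C=Cc2cccc(OCc3ccccc3)c2O1 | intermediate
5 | 2,2-dimethylchroman-8-ol (2,2-dimethyl-3,4-dihydro-2H-chromen-8-ol) | CC1(C)CCc2cccc(O)c2O1 | intermediate
6 | 5-bromo-2,2-dimethylchroman-8-ol | CC1(C)CCc2c(Br)ccc(O)c2O1 | intermediate
7 | 8-(benzyloxy)-5-bromo-2,2-dimethylchroman | CC1(C)CCc2c(Br)ccc(OCc3ccccc3)c2O1 | intermediate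
8 | 2-[8-(benzyloxy)-2,2-dimethylchroman-5-yl]-4,4,5,5-tetramethyl-1,3,2-dioxaborolane | CC1(C)CCc2c(B3OC(C)(C)C(C)(C)O3)ccc(OCc3ccccc3)c2O1 | intermediate
9 | 4H-pyran-4-one | O=c1ccocc1 | starting material
10 | 3,5-dibromo-4H-pyran-4-one | O=c1c(Br)cocc1Br | intermediate
11 | 3-[8-(benzyloxy)-2,2-dimethylchroman-5-yl]-5-bromo-4H-pyran-4-one | O=c1c(Br)cocc1-c1ccc(OCc2ccccc2)c2OC(C)(C)CCc12 | intermediate
12 | methyl acetoacetate | COC(=O)CC(C)=O | starting material
13 | methyl 3-(trimethylsilyloxy)but-2-enoate (E/Z mixture) | COC(=O)C=C(C)O[Si](C)(C)C | intermediate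
14 | lithium 1-methoxy-3-(trimethylsilyloxy)buta-1,3-dien-1-olate (not isolated) | [Li+].COC([O-])=CC(=C)O[Si](C)(C)C | intermediate
15 | 1-methoxy-1,3-bis(trimethylsilyloxy)buta-1,3-diene | COC(O[Si](C)(C)C)=CC(=C)O[Si](C)(C)C | intermediate
16 | 3-[8-(benzyloxy)-2,2-dimethylchroman-5-yl]-5-bromo-4-(trimethylsilyloxy)pyrylium trifluoromethanesulfonate (not isolated) | C[Si](C)(C)Oc1c(Br)c[o+]cc1-c1ccc(OCc2ccccc2)c2OC(C)(C)CCc12.[O-]S(=O)(=O)C(F)(F)F | intermediate
17 | 3-[8-(benzyloxy)-2,2-dimethylchroman-5-yl]-4a-bromo-5-methoxy-5,7-bis(trimethylsilyloxy)-4a,5,8,8a-tetrahydro-4H-chromen-4-one, racemic, Br and H-8a cis, both epimers at C5 (not isolated) | O=C1C(c3ccc(OCc4ccccc4)c4OC(C)(C)CCc34)=CO[C@@H]2CC(O[Si](C)(C)C)=CC(OC)(O[Si](C)(C)C)[C@]12Br | intermediate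
18 | 3-[8-(benzyloxy)-2,2-dimethylchroman-5-yl]-5-methoxy-5,7-bis(trimethylsilyloxy)-5,8-dihydro-4H-chromen-4-one, racemic (not isolated) | O=C1C(c3ccc(OCc4ccccc4)c4OC(C)(C)CCc34)=COC2=C1C(OC)(O[Si](C)(C)C)C=C(O[Si](C)(C)C)C2 | intermediate
19 | 3-[8-(benzyloxy)-2,2-dimethylchroman-5-yl]-5,7-dihydroxy-4H-chromen-4-one | CC1(C)CCc2c(-c3coc4cc(O)cc(O)c4c3=O)ccc(OCc3ccccc3)c2O1 | intermediate
20 | 3-(8-hydroxy-2,2-dimethylchroman-5-yl)-5,7-dihydroxy-4H-chromen-4-one | CC1(C)CCc2c(-c3coc4cc(O)cc(O)c4c3=O)ccc(O)c2O1 | target

Total step count: 12. Longest linear sequence: 9 steps (steps 1–6, 8, 11, 12).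

Steps most likely to fail

Step 11. Several processes could divert the annulation:
- the diene may add to the aryl-bearing enone arm;
- the sequence may stop at the open-chain conjugate adduct without the second C–C bond forming;
- ring C may open by a retro-oxa-Michael reaction;
- the ring-fusion bromine may be lost as an electrophile instead of as HBr, giving 5-deoxy products;
- silanol may be lost in place of methanol, leaving a 5-methyl ether.

The fallback brings ring A in ready-made by known chemistry and sets out from boronate 8. Commercial 2,4,6-trihydroxyacetophenone is dibenzylated (BnBr, K2CO3, acetone) to 1-[2,4-bis(benzyloxy)-6-hydroxyphenyl]ethan-1-one F1. This is condensed with N,N-dimethylformamide dimethyl acetal to (E)-1-[2,4-bis(benzyloxy)-6-hydroxyphenyl]-3-(dimethylamino)prop-2-en-1-one F2 and cyclised with iodine in methanol to 5,7-bis(benzyloxy)-3-iodo-4H-chromen-4-one F3. Suzuki–Miyaura coupling of F3 with 8 (Pd(PPh3)4, Na2CO3, DME/H2O) should give 5,7-bis(benzyloxy)-3-[8-(benzyloxy)-2,2-dimethylchroman-5-yl]-4H-chromen-4-one F4. Hydrogenolysis of its three benzyl ethers over Pd/C comes back to the route at target 20.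

Step 8. Over-arylation to the 3,5-diaryl pyranone, or opening of the pyranone ring by the aqueous base, could erode the mono-coupling. The fallback replaces statistical control by halogen differentiation and sets out from 9. Monobromination (Br2, 1 equiv, pyridine) gives 3-bromo-4H-pyran-4-one F5, and α-iodination of the remaining enone arm (I2, pyridine, CH2Cl2) gives 3-bromo-5-iodo-4H-pyran-4-one F6. Oxidative addition should then select the C–I bond in the coupling with 8 (Pd(PPh3)4, K3PO4, 40 °C), which comes back to the route at 11.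

Step 4. Bromination ortho to the hydroxyl (C7) or a second bromination could compete with attack at C5. The fallback fixes the bromine position before the chroman is built; it sets out from alkyne 2 and commercial 2-(benzyloxy)-5-bromobenzaldehyde, in which bromine already stands para to the benzyloxy group. Baeyer–Villiger oxidation (mCPBA, CH2Cl2) gives 2-(benzyloxy)-5-bromophenyl formate F7, which is hydrolysed (KOH, MeOH/H2O) to 2-(benzyloxy)-5-bromophenol F8. Copper-catalysed O-alkylation with 2 gives 1-(benzyloxy)-4-bromo-2-[(2-methylbut-3-yn-2-yl)oxy]benzene F9, and thermal Claisen cyclisation gives 8-(benzyloxy)-5-bromo-2,2-dimethyl-2H-chromene F10. Homogeneous hydrogenation with RhCl(PPh3)3 and H2, which spares the aryl bromide and the benzyl ether, comes back to the route at 7.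

Further compounds
F1 | step 11 | 1-[2,4-bis(benzyloxy)-6-hydroxyphenyl]ethan-1-one | CC(=O)c1c(O)cc(OCc2ccccc2)cc1OCc1ccccc1
F2 | step 11 | (E)-1-[2,4-bis(benzyloxy)-6-hydroxyphenyl]-3-(dimethylamino)prop-2-en-1-one | CN(C)/C=C/C(=O)c1c(O)cc(OCc2ccccc2)cc1OCc1ccccc1
F3 | step 11 | 5,7-bis(benzyloxy)-3-iodo-4H-chromen-4-one | O=c1c(I)coc2cc(OCc3ccccc3)cc(OCc3ccccc3)c12
F4 | step 11 | 5,7-bis(benzyloxy)-3-[8-(benzyloxy)-2,2-dimethylchroman-5-yl]-4H-chromen-4-one | CC1(C)CCc2c(-c3coc4cc(OCc5ccccc5)cc(OCc5ccccc5)c4c3=O)ccc(OCc3ccccc3)c2O1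
F5 | step 8 | 3-bromo-4H-pyran-4-one | O=c1ccocc1Br
F6 | step 8 | 3-bromo-5-iodo-4H-pyran-4-one | O=c1c(Br)cocc1I
F7 | step 4 | 2-(benzyloxy)-5-bromophenyl formate | O=COc1cc(Br)ccc1OCc1ccccc1
F8 | step 4 | 2-(benzyloxy)-5-bromophenol | Oc1cc(Br)ccc1OCc1ccccc1
F9 | step 4 | 1-(benzyloxy)-4-bromo-2-[(2-methylbut-3-yn-2-yl)oxy]benzene | C#CC(C)(C)Oc1cc(Br)ccc1OCc1ccccc1
F10 | step 4 | 8-(benzyloxy)-5-bromo-2,2-dimethyl-2H-chromene | CC1(C)C=Cc2c(Br)ccc(OCc3ccccc3)c2O1
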